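## Retrosynthetic overview

1. Ring numbering: C1 aryl-bearing CH, C2 CMe2, C3 CH2, C4 CH–isopropenyl, C5 CH2. The target is the C1/C4-trans (1R,4R) isomer. The benzoyl group (directed ortho-lithiation) and the free phenols (MOM removal) are installed last on a purchased aromatic ring.
2. Key disconnection: the C4–C5 ring bond together with the C4–isopropenyl bond. The open-chain nitroalkane O2N–CH2(C5)–CH(Ar)(C1)–CMe2(C2)–CH=CH2(C3=C4) and 2-bromopropene are joined in one palladium cascade (vinylation, one-carbon palladium migration, nitronate capture). The nitro group on C5 is then removed with Bu3SnH.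
3. The open-chain precursor comes from Wittig methylenation of the aldehyde formed by an organocatalytic Michael addition of isobutyraldehyde to the aryl nitroalkene (sets C1, forges the congested C1–C2 bond). The nitroalkene comes from protected phloroglucinaldehyde and nitromethane.
4. Enabling feature: the quaternary C2 has no hydrogen and lies between C1 and C3, so palladium on C3 can only move to C4. C5 is a bare ring CH2 flanked by C1 and C4, so it can carry a nitro group that first activates the Michael acceptor, then serves as the ring-closing carbon nucleophile, then leaves.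
5. Order of ring formation: benzene ring (purchased), then the cyclopentane (step 5, the only ring-forming step).

Key step: step 5

Remark on the chemistry: both antipodes of the step 3 catalyst are commercial; the one that directs attack to the Re face of the nitroalkene β-carbon is used.

## Route

Step 1
Reactants: 1 2,4,6-trihydroxybenzaldehyde
Product: 2 2,4,6-tris(methoxymethoxy)benzaldehyde
Conditions: NaH (3.6 equiv), MOMCl (3.6 equiv), DMF, 0 °C → rt
Reagents that add atoms: chloromethyl methyl ether (MOMCl), COCCl
Why: Williamson etherification of the three phenoxides with the reactive α-chloro ether; the aldehyde is inert to NaH and no stereocenter is involved.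

Step 2
Reactants: 2 2,4,6-tris(methoxymethoxy)benzaldehyde; 3 nitromethane
Product: 5 1,3,5-tris(methoxymethoxy)-2-[(E)-2-nitroethenyl]benzene, via nitroaldol 4 (not isolated)
Conditions: NH4OAc (0.5 equiv), CH3NO2 as solvent, 90 °C
Reagents that add atoms: none
Why: Henry (nitroaldol) reaction followed by in situ dehydration of 4, driven by conjugation with the electron-rich ring, should give the (E)-nitroalkene.

Step 3
Reactants: 5 1,3,5-tris(methoxymethoxy)-2-[(E)-2-nitroethenyl]benzene; 6 isobutyraldehyde (2-methylpropanal)
Product: 7 (3S)-2,2-dimethyl-4-nitro-3-[2,4,6-tris(methoxymethoxy)phenyl]butanal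
Conditions: trans-1-(2-aminocyclohexyl)-3-[3,5-bis(trifluoromethyl)phenyl]thiourea, single enantiomer (20 mol %), PhCO2H (20 mol %), H2O (2 equiv), 6 (4 equiv), toluene, rt
Reagents that add atoms: none
Why: Organocatalytic asymmetric Michael addition: the primary amine forms the enamine of 6 while the thiourea hydrogen-bonds the nitro group of 5, so the new quaternary carbon attacks the Re face of the β-carbon and the benzylic stereocenter (3S) is set under catalyst control.

Step 4
Reactants: 7 (3S)-2,2-dimethyl-4-nitro-3-[2,4,6-tris(methoxymethoxy)phenyl]butanal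
Product: 8 2-[(2R)-3,3-dimethyl-1-nitropent-4-en-2-yl]-1,3,5-tris(methoxymethoxy)benzene
Conditions: Ph3PCH3Br (2.5 equiv), KN(SiMe3)2 (2.4 equiv), THF, 0 °C; then 7, −78 °C → rt; aq. NH4Cl
Reagents that add atoms: methyltriphenylphosphonium bromide, C[P+](c1ccccc1)(c1ccccc1)c1ccccc1.[Br-]
Why: Wittig methylenation of a non-enolisable aldehyde; the extra ylide only parks the acidic CH2NO2 group as its potassium nitronate until work-up, and the benzylic center is untouched (the descriptor changes from S to R only because the substituent ranking changes).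

Step 5
Reactants: 8 2-[(2R)-3,3-dimethyl-1-nitropent-4-en-2-yl]-1,3,5-tris(methoxymethoxy)benzene; 9 2-bromopropene
Product: 12 1,3,5-tris(methoxymethoxy)-2-[(1R,4R)-2,2-dimethyl-5-nitro-4-(prop-1-en-2-yl)cyclopentyl]benzene as a mixture of C5 epimers, via alkylpalladium bromide 10 (not isolated), via allylpalladium bromide 11 (not isolated)
Conditions: Pd(OAc)2 (5 mol %), n-Bu4NCl (1.1 equiv), Na2CO3 (2.5 equiv), 9 (3 equiv), DMF, 80 °C, sealed tube
Reagents that add atoms: none
Why: Proposed new method: zerovalent palladium (formed in situ from Pd(OAc)2) inserts into the C–Br bond of 9, the isopropenylpalladium species adds across the terminal vinyl group of 8 with the isopropenyl group going to the CH2 terminus (10), and because the neighbouring quaternary C2 has no hydrogen, β-hydride elimination and re-addition can only move palladium one carbon toward the new alkene to give the η3-allyl complex 11, which the nitronate of the CH2NO2 group attacks at its substituted terminus anti to the metal, closing the C4–C5 bond and releasing zerovalent palladium. The closest known reaction type is the palladium-catalysed coupling of vinylic halides with terminal olefinic sulfonamides, where the same insertion/migration sequence ends in intramolecular amination to 2-alkenylpyrrolidines, together with the three-component versions using amines or stabilised carbanions and the Tsuji–Trost C-allylation of nitronates; the new element is a tethered carbon nucleophile. The cyclopentane is closed in the 5-exo mode (nitronate carbon onto the internal terminus of an exocyclic allyl unit), since attack at the CH2 terminus would need a seven-membered ring and an anti-carbopalladation of the alkene would need a four-membered ring. C4 is controlled by the existing C1 stereocenter: the two faces of the allyl unit interconvert by η3–η1–η3 isomerisation at the CH2 end, and closure should run through the chair-like transition state with the aryl group pseudo-equatorial and anti to the nitronate N–O bonds (allylic strain), which leads to the C1/C4-trans product, while C5 epimerises through the nitronate and is erased in step 6. The step needs regioselective insertion, one-directional palladium migration and C- over O-alkylation, secured respectively by the terminal neopentyl-type alkene, by the hydrogen-free C2 and by ring size (five-membered C-attack against seven-membered O-attack), and the gem-dimethyl group also favours cyclisation.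

Step 6
Reactants: 12 1,3,5-tris(methoxymethoxy)-2-[(1R,4R)-2,2-dimethyl-5-nitro-4-(prop-1-en-2-yl)cyclopentyl]benzene
Product: 13 1,3,5-tris(methoxymethoxy)-2-[(1R,4R)-2,2-dimethyl-4-(prop-1-en-2-yl)cyclopentyl]benzene
Conditions: Bu3SnH (5 equiv), AIBN (0.3 equiv in portions), toluene, 110 °C
Reagents that add atoms: none
Why: Radical denitration: the Bu3Sn radical adds to a nitro oxygen and the adduct fragments to the secondary C5 radical, which at high Bu3SnH concentration should abstract hydrogen faster than it can rearrange, so C5 becomes a CH2 group and C1 and C4 are untouched.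

Step 7
Reactants: 13 1,3,5-tris(methoxymethoxy)-2-[(1R,4R)-2,2-dimethyl-4-(prop-1-en-2-yl)cyclopentyl]benzene; 14 N-methoxy-N-methylbenzamide
Product: 16 {3-[(1R,4R)-2,2-dimethyl-4-(prop-1-en-2-yl)cyclopentyl]-2,4,6-tris(methoxymethoxy)phenyl}(phenyl)methanone, via aryllithium 15 (not isolated)
Conditions: n-BuLi (1.1 equiv), THF, 0 °C; then 14 (1.3 equiv), −78 °C → rt; H2O
Reagents that add atoms: none
Why: Directed ortho-metalation at the ring position flanked by two OMOM groups (the two free ring positions are equivalent) followed by acyl substitution on the N-methoxy-N-methylamide, whose chelated tetrahedral adduct prevents over-addition.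

Step 8
Reactants: 16 {3-[(1R,4R)-2,2-dimethyl-4-(prop-1-en-2-yl)cyclopentyl]-2,4,6-tris(methoxymethoxy)phenyl}(phenyl)methanone
Product: 17 {3-[(1R,4R)-2,2-dimethyl-4-(prop-1-en-2-yl)cyclopentyl]-2,4,6-trihydroxyphenyl}(phenyl)methanone
Conditions: HCl (2 M in MeOH), rt → 40 °C
Reagents that add atoms: none
Why: Acid-catalysed methanolysis of the three aryl MOM acetals; the 1,1-disubstituted alkene should tolerate dilute acid at this temperature and, being trans to the aryl group across the ring, cannot be trapped by an ortho-hydroxyl group.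

## Compound list

1 | 2,4,6-trihydroxybenzaldehyde | O=Cc1c(O)cc(O)cc1O | starting material
2 | 2,4,6-tris(methoxymethoxy)benzaldehyde | O=Cc1c(OCOC)cc(OCOC)cc1OCOC | intermediate
3 | nitromethane | C[N+](=O)[O-] | starting material
4 | 2-nitro-1-[2,4,6-tris(methoxymethoxy)phenyl]ethan-1-ol (racemic, not isolated) | OC(C[N+](=O)[O-])c1c(OCOC)cc(OCOC)cc1OCOC | intermediate
5 | 1,3,5-tris(methoxymethoxy)-2-[(E)-2-nitroethenyl]benzene | [O-][N+](=O)/C=C/c1c(OCOC)cc(OCOC)cc1OCOC | intermediate
6 | isobutyraldehyde (2-methylpropanal) | CC(C)C=O | starting material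
7 | (3S)-2,2-dimethyl-4-nitro-3-[2,4,6-tris(methoxymethoxy)phenyl]butanal | [O-][N+](=O)C[C@@H](c1c(OCOC)cc(OCOC)cc1OCOC)C(C)(C)C=O | intermediate
8 | 2-[(2R)-3,3-dimethyl-1-nitropent-4-en-2-yl]-1,3,5-tris(methoxymethoxy)benzene | [O-][N+](=O)C[C@@H](c1c(OCOC)cc(OCOC)cc1OCOC)C(C)(C)C=C | intermediate
9 | 2-bromopropene | CC(Br)=C | starting material
10 | bromo{2,5,5-trimethyl-7-nitro-6-[2,4,6-tris(methoxymethoxy)phenyl]hept-1-en-4-yl}palladium, σ-alkyl complex of divalent palladium (not isolated) | [O-][N+](=O)C[C@@H](c1c(OCOC)cc(OCOC)cc1OCOC)C(C)(C)C([Pd]Br)CC(C)=C | intermediate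
11 | bromo{2,5,5-trimethyl-7-nitro-6-[2,4,6-tris(methoxymethoxy)phenyl]hept-1-en-3-yl}palladium, η3-allyl complex of divalent palladium drawn in its σ-form (not isolated) | [O-][N+](=O)C[C@@H](c1c(OCOC)cc(OCOC)cc1OCOC)C(C)(C)CC([Pd]Br)C(C)=C | intermediate
12 | 1,3,5-tris(methoxymethoxy)-2-[(1R,4R)-2,2-dimethyl-5-nitro-4-(prop-1-en-2-yl)cyclopentyl]benzene, both C5 epimers (C5 left undefined) | C=C(C)[C@@H]1C([N+](=O)[O-])[C@@H](c2c(OCOC)cc(OCOC)cc2OCOC)C(C)(C)C1 | intermediate
13 | 1,3,5-tris(methoxymethoxy)-2-[(1R,4R)-2,2-dimethyl-4-(prop-1-en-2-yl)cyclopentyl]benzene | C=C(C)[C@@H]1C[C@@H](c2c(OCOC)cc(OCOC)cc2OCOC)C(C)(C)C1 | intermediate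
14 | N-methoxy-N-methylbenzamide | CON(C)C(=O)c1ccccc1 | starting material
15 | {3-[(1R,4R)-2,2-dimethyl-4-(prop-1-en-2-yl)cyclopentyl]-2,4,6-tris(methoxymethoxy)phenyl}lithium (not isolated) | C=C(C)[C@@H]1C[C@@H](c2c(OCOC)cc(OCOC)c([Li])c2OCOC)C(C)(C)C1 | intermediate
16 | {3-[(1R,4R)-2,2-dimethyl-4-(prop-1-en-2-yl)cyclopentyl]-2,4,6-tris(methoxymethoxy)phenyl}(phenyl)methanone | C=C(C)[C@@H]1C[C@@H](c2c(OCOC)cc(OCOC)c(C(=O)c3ccccc3)c2OCOC)C(C)(C)C1 | intermediate
17 | {3-[(1R,4R)-2,2-dimethyl-4-(prop-1-en-2-yl)cyclopentyl]-2,4,6-trihydroxyphenyl}(phenyl)methanone | C=C(C)[C@@H]1C[C@@H](c2c(O)cc(O)c(C(=O)c3ccccc3)c2O)C(C)(C)C1 | target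

## Step count and risks

Total step count: 8. Longest linear sequence: 8 steps (1 to 17).

Steps most likely to fail:

**Step 5 (key step).** The C-allylation may show insufficient face selectivity (C1/C4-cis instead of trans). The palladium hydride may also be lost after β-hydride elimination, releasing the open-chain 1,3-diene instead of the allyl complex.

The fallback sets out from 8 and returns at 12, using known reactions only. Hydroboration of the vinyl group with 9-BBN-H (THF, rt) and oxidation with NaBO3·4H2O should give (4R)-3,3-dimethyl-5-nitro-4-[2,4,6-tris(methoxymethoxy)phenyl]pentan-1-ol F1. Oxidation with the periodinane DMP (CH2Cl2, NaHCO3) gives (4R)-3,3-dimethyl-5-nitro-4-[2,4,6-tris(methoxymethoxy)phenyl]pentanal F2. Its nitronate (Et3N, CH2Cl2) closes the C4–C5 bond in an intramolecular Henry reaction to (3R)-4,4-dimethyl-2-nitro-3-[2,4,6-tris(methoxymethoxy)phenyl]cyclopentan-1-ol F3. Mesylation and elimination (MeSO2Cl, Et3N) give (5R)-4,4-dimethyl-1-nitro-5-[2,4,6-tris(methoxymethoxy)phenyl]cyclopent-1-ene F4. Conjugate addition of CH2=C(CH3)MgBr (CuBr·SMe2, THF, −78 °C) from the face away from the aryl group, followed by protonation, should return 12.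

**Step 6.** Homolysis of the secondary C–NO2 bond may be slow, with competing N–O reduction toward the oxime and vinyl migration in the intermediate radical.

The fallback sets out from 12 and returns at 13. LiAlH4 (THF, 0 °C → reflux) reduces the nitro group to (2R,5R)-3,3-dimethyl-5-(prop-1-en-2-yl)-2-[2,4,6-tris(methoxymethoxy)phenyl]cyclopentan-1-amine F5 (epimers at C1). Hydrodeamination with the anomeric amide N-(benzyloxy)-N-(pivaloyloxy)-4-(trifluoromethyl)benzamide (MeCN, 45 °C) passes through a monosubstituted diazene that loses N2 and should give 13.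

**Step 3.** The hindered enamine may add sluggishly to the electron-rich, doubly ortho-substituted nitroalkene, and an uncatalysed background path may erode enantioselectivity.

The fallback sets out from 5 (with 6) and returns at 7. Condensation of 6 with 1-amino-2-(methoxymethyl)pyrrolidine (enantiomer chosen for the 3R configuration of F7) gives the hydrazone (E)-N-[2-(methoxymethyl)pyrrolidin-1-yl]-2-methylpropan-1-imine F6. Its lithium azaenolate (LiN(i-Pr)2, THF, −78 °C) is a much stronger nucleophile than the enamine and should add to 5 at −100 °C under auxiliary control. This gives (3R)-(E)-N-[2-(methoxymethyl)pyrrolidin-1-yl]-2,2-dimethyl-4-nitro-3-[2,4,6-tris(methoxymethoxy)phenyl]butan-1-imine F7. Hydrolysis with aqueous oxalic acid (Et2O, rt) releases the auxiliary and returns 7 (the descriptor changes to S only through the change in substituent ranking).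

## Further compounds

F1 | step 5 | (4R)-3,3-dimethyl-5-nitro-4-[2,4,6-tris(methoxymethoxy)phenyl]pentan-1-ol | [O-][N+](=O)C[C@@H](c1c(OCOC)cc(OCOC)cc1OCOC)C(C)(C)CCO
F2 | step 5 | (4R)-3,3-dimethyl-5-nitro-4-[2,4,6-tris(methoxymethoxy)phenyl]pentanal | [O-][N+](=O)C[C@@H](c1c(OCOC)cc(OCOC)cc1OCOC)C(C)(C)CC=O
F3 | step 5 | (3R)-4,4-dimethyl-2-nitro-3-[2,4,6-tris(methoxymethoxy)phenyl]cyclopentan-1-ol (C1 and C2 undefined) | OC1C([N+](=O)[O-])[C@@H](c2c(OCOC)cc(OCOC)cc2OCOC)C(C)(C)C1
F4 | step 5 | (5R)-4,4-dimethyl-1-nitro-5-[2,4,6-tris(methoxymethoxy)phenyl]cyclopent-1-ene | [O-][N+](=O)C1=CCC(C)(C)[C@@H]1c2c(OCOC)cc(OCOC)cc2OCOC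
F5 | step 6 | (2R,5R)-3,3-dimethyl-5-(prop-1-en-2-yl)-2-[2,4,6-tris(methoxymethoxy)phenyl]cyclopentan-1-amine (C1 undefined) | C=C(C)[C@@H]1C(N)[C@@H](c2c(OCOC)cc(OCOC)cc2OCOC)C(C)(C)C1
F6 | step 3 | (E)-N-[2-(methoxymethyl)pyrrolidin-1-yl]-2-methylpropan-1-imine (one enantiomer; the structures of F6 and F7 do not show the hand of the auxiliary) | COCC1CCCN1/N=C/C(C)C
F7 | step 3 | (3R)-(E)-N-[2-(methoxymethyl)pyrrolidin-1-yl]-2,2-dimethyl-4-nitro-3-[2,4,6-tris(methoxymethoxy)phenyl]butan-1-imine | COCC1CCCN1/N=C/C(C)(C)[C@H](c2c(OCOC)cc(OCOC)cc2OCOC)C[N+](=O)[O-]
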